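**Plan**

- Cuts: the C8 ester and the C9 carbinol are adjusted last. The furanone bonds O–C3 and C1–C10 are then cut together, which opens the bridged ten-membered ring to an 11-membered 2-ynoate macrolactone (ester oxygen on C10, C9 held as a ketone). This is cut at the ester bond and at C6–C7 into a C1–C6 enynal ester and a C7–C14 bromomethyl enoate.
- Enabling feature: C10 of the 2-acyl-3(2H)-furanone carries the ring oxygen and, through C9, a carbon that can sit at the ketone level. C10 is therefore the α-carbon of an α-acyloxy ketone, and the acyl group on that oxygen (C1–C2≡C3) already holds the ynone carbon C3 in reach of the oxygen for the five-membered closure.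
- Forward order: two fragments, then Barbier allylation closing the cis α-methylene-γ-lactone (C6–C7), then Mitsunobu macrolactonisation, then base-induced ring contraction with furanone closure, then C9 reduction, deprotection and methacrylate.
- Stereochemistry: (S)-lactaldehyde and a matched Brown alkoxyallylboration set C8. C8 then relays to C7 and C6 (chair Barbier), to C10 (ring-controlled acyl shift; the lactate centre itself is erased there) and to C9 (chelation-controlled reduction).

Key step: step 14

Remark: the target is taken as drawn, (6S,7S,8S,9S,10R) with a 4Z alkene and a cis-fused 6,7-lactone; germacrane numbering (C1 to C15) is used for all intermediates.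
Remark: (2Z)-3-methylpent-2-en-4-yn-1-ol, 2-(trimethylsilyl)ethyl chloroformate, (2S)-2-(tert-butyldimethylsilyloxy)propanal, allyl methoxymethyl ether, methyl acrylate and methacrylic anhydride are assumed to be commercial.

**Route**

Step 1
Reactants: 1 (2Z)-3-methylpent-2-en-4-yn-1-ol
Product: 2 tert-butyldimethylsilyl ether of 1
Conditions: TBSCl, imidazole, DMF, 0 °C to rt
Reagents that add atoms: tert-butyldimethylsilyl chloride, CC(C)(C)[Si](C)(C)Cl
Why: Imidazole-mediated silylation masks the allylic alcohol so that only the alkyne C–H is deprotonated in the next step.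

Step 2
Reactants: 2 tert-butyldimethylsilyl ether of 1; 3 2-(trimethylsilyl)ethyl chloroformate
Product: 5 2-(trimethylsilyl)ethyl (4Z)-6-(tert-butyldimethylsilyloxy)-4-methylhex-4-en-2-ynoate, via lithium acetylide 4 (not isolated)
Conditions: n-BuLi, THF, −78 °C; then 3, −78 to 0 °C
Reagents that add atoms: none
Why: Alkoxycarbonylation of the alkynyllithium with the chloroformate installs C1 as an ester that fluoride can cleave later under non-basic conditions.

Step 3
Reactants: 5 2-(trimethylsilyl)ethyl (4Z)-6-(tert-butyldimethylsilyloxy)-4-methylhex-4-en-2-ynoate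
Product: 6 2-(trimethylsilyl)ethyl (4Z)-6-hydroxy-4-methylhex-4-en-2-ynoate
Conditions: AcOH–THF–H2O (3:1:1), rt
Reagents that add atoms: none
Why: Mild acid-catalysed hydrolysis removes the primary allylic silyl ether and leaves the silylethyl ester and the Z-enyne untouched.

Step 4
Reactants: 6 2-(trimethylsilyl)ethyl (4Z)-6-hydroxy-4-methylhex-4-en-2-ynoate
Product: 7 2-(trimethylsilyl)ethyl (4Z)-4-methyl-6-oxohex-4-en-2-ynoate (fragment A, C1 to C6 and C15)
Conditions: Dess–Martin periodinane, pyridine, CH2Cl2, 0 °C; used crude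
Reagents that add atoms: none
Why: Buffered Dess–Martin oxidation of the allylic alcohol should give the Z-enal without acid- or base-induced Z to E isomerisation.

Step 5
Reactants: 8 (2S)-2-(tert-butyldimethylsilyloxy)propanal; 9 3-(methoxymethoxy)prop-1-ene
Product: 13 (2S,3R,4S)-2-(tert-butyldimethylsilyloxy)-4-(methoxymethoxy)hex-5-en-3-ol, via (Z)-3-(methoxymethoxy)allyllithium 10 (not isolated), via allylborane 11 (not isolated), via borinate 12 (not isolated)
Conditions: 9, s-BuLi, THF, −78 °C; (+)-Ipc2BOMe; BF3·OEt2; then 8, −78 °C; NaOH, H2O2, 0 °C to rt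
Reagents that add atoms: none
Why: Brown (Z)-γ-alkoxyallylboration through a closed chair transition state gives the syn monoprotected diol, and the Ipc2B reagent from (−)-α-pinene should add to the Re face of 8, which is also the Felkin face (matched pair), so that C8 (hexenol C4) is set as S while C9 and C10 are helper centres that later become sp2.

Step 6
Reactants: 13 (2S,3R,4S)-2-(tert-butyldimethylsilyloxy)-4-(methoxymethoxy)hex-5-en-3-ol
Product: 14 (2S,3R,4S)-2-(tert-butyldimethylsilyloxy)-4-(methoxymethoxy)-3-(triethylsilyloxy)hex-5-ene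
Conditions: TESOTf, 2,6-lutidine, CH2Cl2, −78 °C
Reagents that add atoms: triethylsilyl trifluoromethanesulfonate, CC[Si](CC)(CC)OS(=O)(=O)C(F)(F)F
Why: Silyl triflate silylation protects the hindered C9 hydroxyl with a group that can be removed in the presence of the C10 tert-butyldimethylsilyl ether.

Step 7
Reactants: 14 (2S,3R,4S)-2-(tert-butyldimethylsilyloxy)-4-(methoxymethoxy)-3-(triethylsilyloxy)hex-5-ene
Product: 16 (2R,3R,4S)-4-(tert-butyldimethylsilyloxy)-2-(methoxymethoxy)-3-(triethylsilyloxy)pentanal, via ozonide 15 (not isolated)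
Conditions: O3, CH2Cl2, −78 °C; then PPh3, −78 °C to rt
Reagents that add atoms: ozone, [O-][O+]=O
Why: Ozonolysis with reductive work-up cleaves the vinyl group to the C7 aldehyde while the ethers are inert (the descriptor at C8 changes to R only through the new priority of the formyl group).

Step 8
Reactants: 16 (2R,3R,4S)-4-(tert-butyldimethylsilyloxy)-2-(methoxymethoxy)-3-(triethylsilyloxy)pentanal; 17 methyl acrylate
Product: 18 methyl (4S,5R,6S)-6-(tert-butyldimethylsilyloxy)-3-hydroxy-4-(methoxymethoxy)-2-methylidene-5-(triethylsilyloxy)heptanoate (both C3 epimers)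
Conditions: DABCO, 17 (neat, excess), rt
Reagents that add atoms: none
Why: The Morita–Baylis–Hillman reaction of the electron-poor α-alkoxy aldehyde attaches C11 to C13, and the configuration of the new carbinol C7 is irrelevant because C7 becomes sp2 in the next step.

Step 9
Reactants: 18 methyl (4S,5R,6S)-6-(tert-butyldimethylsilyloxy)-3-hydroxy-4-(methoxymethoxy)-2-methylidene-5-(triethylsilyloxy)heptanoate
Product: 19 methyl (2Z,4S,5R,6S)-2-(bromomethyl)-6-(tert-butyldimethylsilyloxy)-4-(methoxymethoxy)-5-(triethylsilyloxy)hept-2-enoate (fragment B, C7 to C14)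
Conditions: NBS, Me2S, CH2Cl2, −20 °C to rt
Reagents that add atoms: N-bromosuccinimide, O=C1CCC(=O)N1Br
Why: Corey–Kim-type activation of the allylic alcohol followed by SN2′ attack of bromide gives the thermodynamically preferred (Z)-2-(bromomethyl)enoate with C8 cis to the CH2Br group.

Step 10
Reactants: 7 2-(trimethylsilyl)ethyl (4Z)-4-methyl-6-oxohex-4-en-2-ynoate; 19 methyl (2Z,4S,5R,6S)-2-(bromomethyl)-6-(tert-butyldimethylsilyloxy)-4-(methoxymethoxy)-5-(triethylsilyloxy)hept-2-enoate
Product: 22 2-(trimethylsilyl)ethyl (4Z)-5-{(2S,3S)-3-[(1S,2R,3S)-3-(tert-butyldimethylsilyloxy)-2-hydroxy-1-(methoxymethoxy)butyl]-4-methylidene-5-oxooxolan-2-yl}-4-methylpent-4-en-2-ynoate, via allylindium dibromide 20 (not isolated), via open-chain hydroxy ester 21 (not isolated)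
Conditions: In powder, THF–H2O (1:1), rt; then crude adduct, PPTS, MeOH, 40 °C
Reagents that add atoms: none
Why: Barbier allylation through a Zimmerman–Traxler chair with C8 axial (cis to CH2In) gives the syn adduct and hence the cis lactone, while allylic strain holds the C8–H bond in the allyl plane so that the aldehyde approaches C7 anti to the bulky C9 branch and syn to the chelating methoxymethoxy group, which should set 6S and 7S from 8S; the acid then lactonises the adduct and removes the triethylsilyl group.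

Step 11
Reactants: 22 2-(trimethylsilyl)ethyl (4Z)-5-{(2S,3S)-3-[(1S,2R,3S)-3-(tert-butyldimethylsilyloxy)-2-hydroxy-1-(methoxymethoxy)butyl]-4-methylidene-5-oxooxolan-2-yl}-4-methylpent-4-en-2-ynoate
Product: 23 2-(trimethylsilyl)ethyl (4Z)-5-{(2S,3S)-3-[(1S,3S)-3-(tert-butyldimethylsilyloxy)-1-(methoxymethoxy)-2-oxobutyl]-4-methylidene-5-oxooxolan-2-yl}-4-methylpent-4-en-2-ynoate
Conditions: Dess–Martin periodinane, pyridine, CH2Cl2, 0 °C to rt
Reagents that add atoms: none
Why: Dess–Martin oxidation of the only free hydroxyl raises C9 to the ketone level that the key step needs as its activating group.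

Step 12
Reactants: 23 2-(trimethylsilyl)ethyl (4Z)-5-{(2S,3S)-3-[(1S,3S)-3-(tert-butyldimethylsilyloxy)-1-(methoxymethoxy)-2-oxobutyl]-4-methylidene-5-oxooxolan-2-yl}-4-methylpent-4-en-2-ynoate
Product: 24 (4Z)-5-{(2S,3S)-3-[(1S,3S)-3-hydroxy-1-(methoxymethoxy)-2-oxobutyl]-4-methylidene-5-oxooxolan-2-yl}-4-methylpent-4-en-2-ynoic acid
Conditions: Bu4NF, AcOH (1:1), THF, 0 °C to rt
Reagents that add atoms: none
Why: Buffered fluoride cleaves the α-keto silyl ether and, by β-elimination of ethene and fluorotrimethylsilane, the silylethyl ester in one operation without base strong enough to harm the methylene lactone.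

Step 13
Reactants: 24 (4Z)-5-{(2S,3S)-3-[(1S,3S)-3-hydroxy-1-(methoxymethoxy)-2-oxobutyl]-4-methylidene-5-oxooxolan-2-yl}-4-methylpent-4-en-2-ynoic acid
Product: 26 (6S,7S,8S,10R)-macrolactone: 11-membered 2-ynoate lactone closed between O10 and C1 (C9 ketone; 8-methoxymethoxy; cis 6,7-fused α-methylene-γ-lactone; 4Z), via alkoxyphosphonium carboxylate 25 (not isolated)
Conditions: PPh3, DIAD, toluene (0.002 M, slow addition of 24), −10 °C to rt
Reagents that add atoms: none
Why: Mitsunobu macrolactonisation closes the ring by SN2 attack of the carboxylate on the activated α-keto carbinol (inversion at C10, a centre that the next step erases), which avoids acyl activation of the ynoic acid, and the rigid enyne and lactone units leave only four sp3 ring atoms to organise.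

Step 14
Reactants: 26 (6S,7S,8S,10R)-macrolactone
Product: 29 (6S,7S,8S,10S)-3,10-epoxy-8-(methoxymethoxy)-1,9-dioxogermacra-2,4Z,11(13)-trien-12,6-olide, via lithium enolate 27 (not isolated), via ring-contracted alkoxide ynone 28 (not isolated)
Conditions: LiN(SiMe3)2 (1.1 equiv), THF, −78 to −20 °C; then AcOH
Reagents that add atoms: none
Why: Proposed new method: LiN(SiMe3)2 removes the C10 proton of the α-acyloxy ketone, the enolate carbon attacks its own ester carbonyl C1 through an oxirane alkoxide (3-exo-trig) and the C1–O bond breaks, so that the acyl group moves from oxygen to C10 and the 11-membered lactone contracts to the ten-membered carbocycle (C1–C10 bond); the freed tertiary alkoxide then adds to C3 of the bent C2≡C3 ynone in a 5-endo-dig oxa-Michael closure (O–C3 bond) with protonation of C2 by HN(SiMe3)2, which gives the 3(2H)-furanone. The closest known reaction types are the Chan rearrangement of α-acyloxy esters, including its ring-contracting use, and the base-mediated 5-endo-dig cyclisation of α′-hydroxy ynones to 3(2H)-furanones; their coupling on an alkynoyl ester of a ketol inside a macrolactone is the new element. C10 is the only new stereocentre: the ring forces the enolate to carry O10 and C8 cis, lithium chelation between the enolate oxygen and the C8 methoxymethoxy group together with allylic strain places C7, and with it the tether to C1, on one face, and C1 can reach C10 only from the face syn to C7, which corresponds to the target configuration (10S in 29, named 10R once C9 is reduced). The step needs enolisation at C10 and not at C8 (C10 is more acidic and less hindered, and acyl transfer to C8 would demand an eight-membered cycloalkyne), the 1,2-acyl shift in preference to carbon-Michael attack of C10 on C3 (the in-ring ynoate cannot reach that geometry before the shift), and survival of the methylene lactone (one equivalent of a hindered amide base at low temperature). The overall change is an isomerisation driven by loss of the alkyne and of ring strain, and the C9 ketone that makes it possible is removed in step 15.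

Step 15
Reactants: 29 (6S,7S,8S,10S)-3,10-epoxy-8-(methoxymethoxy)-1,9-dioxogermacra-2,4Z,11(13)-trien-12,6-olide
Product: 30 (6S,7S,8S,9S,10R)-3,10-epoxy-9-hydroxy-8-(methoxymethoxy)-1-oxogermacra-2,4Z,11(13)-trien-12,6-olide
Conditions: Zn(BH4)2, Et2O, −30 to 0 °C; H2O
Reagents that add atoms: none
Why: Cram-chelate reduction, in which zinc bridges the C9 carbonyl and the C8 methoxymethoxy oxygen and hydride enters from the side of H8, should give the 8,9-anti alcohol (9S), while the vinylogous ester carbonyl C1 and the lactone are too unreactive to compete.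

Step 16
Reactants: 30 (6S,7S,8S,9S,10R)-3,10-epoxy-9-hydroxy-8-(methoxymethoxy)-1-oxogermacra-2,4Z,11(13)-trien-12,6-olide
Product: 32 (6S,7R,8S,9S,10R)-3,10-epoxy-8,9-dihydroxy-1-oxogermacra-2,4Z,11(13)-trien-12,6-olide, via bromomethyl ether 31 (not isolated)
Conditions: Me2BBr, CH2Cl2, −78 °C; then THF, aq. NaHCO3
Reagents that add atoms: none
Why: Bromodimethylborane cleaves the methoxymethyl acetal at low temperature and the resulting bromomethyl ether is hydrolysed on work-up, conditions under which the lactone, the furanone and the allylic C6–O bond should survive.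

Step 17
Reactants: 32 (6S,7R,8S,9S,10R)-3,10-epoxy-8,9-dihydroxy-1-oxogermacra-2,4Z,11(13)-trien-12,6-olide; 33 methacrylic anhydride
Product: 34 (6S,7S,8S,9S,10R)-3,10-epoxy-9-hydroxy-1-oxogermacra-2,4Z,11(13)-trien-12,6-olid-8-yl 2-methylprop-2-enoate (target)
Conditions: 33 (1.1 equiv), Et3N, DMAP (cat.), CH2Cl2, −20 °C
Reagents that add atoms: none
Why: DMAP-catalysed acylation should select the C8 hydroxyl because the C9 hydroxyl is neopentyl-like, flanked by the quaternary C10.

**Compound list**

1 | (2Z)-3-methylpent-2-en-4-yn-1-ol | C#C/C(C)=C\CO | starting material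
2 | tert-butyldimethylsilyl ether of 1 | C#C/C(C)=C\CO[Si](C)(C)C(C)(C)C | intermediate
3 | 2-(trimethylsilyl)ethyl chloroformate | C[Si](C)(C)CCOC(Cl)=O | starting material
4 | lithium acetylide of 2 | [Li]C#C/C(C)=C\CO[Si](C)(C)C(C)(C)C | intermediate
5 | 2-(trimethylsilyl)ethyl (4Z)-6-(tert-butyldimethylsilyloxy)-4-methylhex-4-en-2-ynoate | C[Si](C)(C)CCOC(=O)C#C/C(C)=C\CO[Si](C)(C)C(C)(C)C | intermediate
6 | 2-(trimethylsilyl)ethyl (4Z)-6-hydroxy-4-methylhex-4-en-2-ynoate | C[Si](C)(C)CCOC(=O)C#C/C(C)=C\CO | intermediate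
7 | 2-(trimethylsilyl)ethyl (4Z)-4-methyl-6-oxohex-4-en-2-ynoate | C[Si](C)(C)CCOC(=O)C#C/C(C)=C\C=O | intermediate
8 | (2S)-2-(tert-butyldimethylsilyloxy)propanal | C[C@H](O[Si](C)(C)C(C)(C)C)C=O | starting material
9 | 3-(methoxymethoxy)prop-1-ene (allyl methoxymethyl ether) | C=CCOCOC | starting material
10 | (Z)-3-(methoxymethoxy)allyllithium | [Li]C/C=C\OCOC | intermediate
11 | (Z)-[3-(methoxymethoxy)allyl]bis(isopinocampheyl)borane, Ipc from (−)-α-pinene | COCO/C=C\CB([C@H]1C[C@H]2C[C@@H]([C@@H]1C)C2(C)C)[C@H]1C[C@H]2C[C@@H]([C@@H]1C)C2(C)C | intermediate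
12 | bis(isopinocampheyl)borinate of 13 | C=C[C@H](OCOC)[C@@H](OB([C@H]1C[C@H]2C[C@@H]([C@@H]1C)C2(C)C)[C@H]1C[C@H]2C[C@@H]([C@@H]1C)C2(C)C)[C@H](C)O[Si](C)(C)C(C)(C)C | intermediate
13 | (2S,3R,4S)-2-(tert-butyldimethylsilyloxy)-4-(methoxymethoxy)hex-5-en-3-ol | C=C[C@H](OCOC)[C@@H](O)[C@H](C)O[Si](C)(C)C(C)(C)C | intermediate
14 | (2S,3R,4S)-2-(tert-butyldimethylsilyloxy)-4-(methoxymethoxy)-3-(triethylsilyloxy)hex-5-ene | C=C[C@H](OCOC)[C@@H](O[Si](CC)(CC)CC)[C@H](C)O[Si](C)(C)C(C)(C)C | intermediate
15 | ozonide (1,2,4-trioxolane) of 14 | C1OC(OO1)[C@H](OCOC)[C@@H](O[Si](CC)(CC)CC)[C@H](C)O[Si](C)(C)C(C)(C)C | intermediate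
16 | (2R,3R,4S)-4-(tert-butyldimethylsilyloxy)-2-(methoxymethoxy)-3-(triethylsilyloxy)pentanal | O=C[C@H](OCOC)[C@@H](O[Si](CC)(CC)CC)[C@H](C)O[Si](C)(C)C(C)(C)C | intermediate
17 | methyl acrylate | C=CC(=O)OC | starting material
18 | methyl (4S,5R,6S)-6-(tert-butyldimethylsilyloxy)-3-hydroxy-4-(methoxymethoxy)-2-methylidene-5-(triethylsilyloxy)heptanoate, both C3 epimers | C=C(C(=O)OC)C(O)[C@H](OCOC)[C@@H](O[Si](CC)(CC)CC)[C@H](C)O[Si](C)(C)C(C)(C)C | intermediate
19 | methyl (2Z,4S,5R,6S)-2-(bromomethyl)-6-(tert-butyldimethylsilyloxy)-4-(methoxymethoxy)-5-(triethylsilyloxy)hept-2-enoate | COC(=O)/C(CBr)=C/[C@H](OCOC)[C@@H](O[Si](CC)(CC)CC)[C@H](C)O[Si](C)(C)C(C)(C)C | intermediate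
20 | allylindium dibromide from 19 (indium on C13) | COC(=O)/C(C[In](Br)Br)=C/[C@H](OCOC)[C@@H](O[Si](CC)(CC)CC)[C@H](C)O[Si](C)(C)C(C)(C)C | intermediate
21 | 2-(trimethylsilyl)ethyl (4Z,6S,7S,8S,9R,10S)-10-(tert-butyldimethylsilyloxy)-6-hydroxy-7-(3-methoxy-3-oxoprop-1-en-2-yl)-8-(methoxymethoxy)-4-methyl-9-(triethylsilyloxy)undec-4-en-2-ynoate | COC(=O)C(=C)[C@@H]([C@@H](O)/C=C(/C)C#CC(=O)OCC[Si](C)(C)C)[C@H](OCOC)[C@@H](O[Si](CC)(CC)CC)[C@H](C)O[Si](C)(C)C(C)(C)C | intermediate
22 | 2-(trimethylsilyl)ethyl (4Z)-5-{(2S,3S)-3-[(1S,2R,3S)-3-(tert-butyldimethylsilyloxy)-2-hydroxy-1-(methoxymethoxy)butyl]-4-methylidene-5-oxooxolan-2-yl}-4-methylpent-4-en-2-ynoate | COCO[C@@H]([C@H]1C(=C)C(=O)O[C@H]1/C=C(/C)C#CC(=O)OCC[Si](C)(C)C)[C@@H](O)[C@H](C)O[Si](C)(C)C(C)(C)C | intermediate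
23 | 2-(trimethylsilyl)ethyl (4Z)-5-{(2S,3S)-3-[(1S,3S)-3-(tert-butyldimethylsilyloxy)-1-(methoxymethoxy)-2-oxobutyl]-4-methylidene-5-oxooxolan-2-yl}-4-methylpent-4-en-2-ynoate | COCO[C@@H]([C@H]1C(=C)C(=O)O[C@H]1/C=C(/C)C#CC(=O)OCC[Si](C)(C)C)C(=O)[C@H](C)O[Si](C)(C)C(C)(C)C | intermediate
24 | (4Z)-5-{(2S,3S)-3-[(1S,3S)-3-hydroxy-1-(methoxymethoxy)-2-oxobutyl]-4-methylidene-5-oxooxolan-2-yl}-4-methylpent-4-en-2-ynoic acid | COCO[C@@H]([C@H]1C(=C)C(=O)O[C@H]1/C=C(/C)C#CC(=O)O)C(=O)[C@H](C)O | intermediate
25 | alkoxyphosphonium carboxylate of 24 (O10–PPh3 cation, C1 carboxylate) | COCO[C@@H]([C@H]1C(=C)C(=O)O[C@H]1/C=C(/C)C#CC(=O)[O-])C(=O)[C@H](C)O[P+](c2ccccc2)(c2ccccc2)c2ccccc2 | intermediate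
26 | (6S,7S,8S,10R)-macrolactone: 11-membered 2-ynoate lactone closed between O10 and C1, C9 ketone, 8-methoxymethoxy, cis 6,7-fused α-methylene-γ-lactone, 4Z | COCO[C@H]1[C@H]2C(=C)C(=O)O[C@H]2/C=C(/C)C#CC(=O)O[C@H](C)C1=O | intermediate
27 | lithium C9=C10 enolate of 26 (O10 and C8 cis) | COCO[C@H]1[C@H]2C(=C)C(=O)O[C@H]2/C=C(/C)C#CC(=O)O/C(C)=C1/O[Li] | intermediate
28 | ring-contracted ten-membered 2-yne-1,9-dione with lithium alkoxide on C10 | COCO[C@H]1[C@H]2C(=C)C(=O)O[C@H]2/C=C(/C)C#CC(=O)[C@](C)(O[Li])C1=O | intermediate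
29 | (6S,7S,8S,10S)-3,10-epoxy-8-(methoxymethoxy)-1,9-dioxogermacra-2,4Z,11(13)-trien-12,6-olide | COCO[C@H]1[C@H]2C(=C)C(=O)O[C@H]2/C=C(/C)C2=CC(=O)[C@](C)(O2)C1=O | intermediate
30 | (6S,7S,8S,9S,10R)-3,10-epoxy-9-hydroxy-8-(methoxymethoxy)-1-oxogermacra-2,4Z,11(13)-trien-12,6-olide | COCO[C@H]1[C@H]2C(=C)C(=O)O[C@H]2/C=C(/C)C2=CC(=O)[C@](C)(O2)[C@H]1O | intermediate
31 | 8-O-(bromomethyl) ether of 32 | BrCO[C@H]1[C@H]2C(=C)C(=O)O[C@H]2/C=C(/C)C2=CC(=O)[C@](C)(O2)[C@H]1O | intermediate
32 | (6S,7R,8S,9S,10R)-3,10-epoxy-8,9-dihydroxy-1-oxogermacra-2,4Z,11(13)-trien-12,6-olide | O[C@H]1[C@H]2C(=C)C(=O)O[C@H]2/C=C(/C)C2=CC(=O)[C@](C)(O2)[C@H]1O | intermediate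
33 | methacrylic anhydride | C=C(C)C(=O)OC(=O)C(C)=C | starting material
34 | (6S,7S,8S,9S,10R)-3,10-epoxy-9-hydroxy-1-oxogermacra-2,4Z,11(13)-trien-12,6-olid-8-yl 2-methylprop-2-enoate | C=C(C)C(=O)O[C@H]1[C@H]2C(=C)C(=O)O[C@H]2/C=C(/C)C2=CC(=O)[C@](C)(O2)[C@H]1O | target

**Count and risks**

Total step count: 17. Longest linear sequence: 13 steps (steps 5 to 17, from 8 and 9); the other branch (steps 1 to 4, then 10 to 17) has 12.

Most likely to fail, step 14 (labelled step): enolisation may occur at C8 or at C7 of the methylene lactone, the C10 enolate may close on C3 as a carbon nucleophile, or the acyl shift may take place on the wrong face of the enolate. The fallback uses the two bond formations in the opposite, stepwise order known from the Fiesselmann-type synthesis of 3-oxo-2,3-dihydrofurans from α-hydroxy carbonyl compounds and alkynoates. It sets out from 23: HF·pyridine in THF should remove only the C10 silyl ether and give the 2-(trimethylsilyl)ethyl ester of the hydroxy ketone F1. Cs2CO3 in MeCN at high dilution should then add the C10 hydroxyl to C3 of the ynoate to give the nine-membered (Z)-β-alkoxyacrylate F2, whose C10 enolate closes on the C1 ester in a Dieckmann reaction with loss of 2-(trimethylsilyl)ethanol. This comes back to the route at 29, and C10 is again set under ring control.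

Second, step 13: ring closure to the 11-membered lactone may lose out to oligomerisation, or the phosphine may add to the ynoate. The fallback forms the other ester bond (O–C1 instead of O–C10). It sets out from 24 and uses Shiina macrolactonisation (2-methyl-6-nitrobenzoic anhydride, DMAP, Et3N, toluene, slow addition), which acylates the hydroxyl with retention and should give the (6S,7S,8S,10S)-macrolactone F3, the C10 epimer of 26. Because step 14 planarises C10, F3 gives the same enolate 27 and comes back to the route at 29.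

Third, step 10: facial selectivity at C7 may be poor, the Z-enal may isomerise under the Lewis acidic indium salts in water, or the allylmetal may undergo 1,4-elimination of the C8 alkoxy group. The fallback changes the nucleophile to an allylboron reagent that reacts thermally through a closed six-membered transition state without metal salts or water. It sets out from 19: borylation with bis(pinacolato)diboron and the zerovalent palladium catalyst Pd2(dba)3 in toluene should give the pinacol allylboronate F4 with the borylmethyl group cis to C8. Heating F4 with 7 in toluene should give the pinacol borate F5 of the syn adduct, which is hydrolysed on work-up to 21. PPTS in MeOH then gives 22, where the fallback comes back to the route.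

Further compounds
F1 | step 14 | 2-(trimethylsilyl)ethyl (4Z)-5-{(2S,3S)-3-[(1S,3S)-3-hydroxy-1-(methoxymethoxy)-2-oxobutyl]-4-methylidene-5-oxooxolan-2-yl}-4-methylpent-4-en-2-ynoate | COCO[C@@H]([C@H]1C(=C)C(=O)O[C@H]1/C=C(/C)C#CC(=O)OCC[Si](C)(C)C)C(=O)[C@H](C)O
F2 | step 14 | nine-membered cyclic enol ether from addition of O10 to C3 of F1, (Z)-β-alkoxyacrylate with the ester cis to O10, (6S,7S,8S,10S) | COCO[C@H]1[C@H]2C(=C)C(=O)O[C@H]2/C=C(/C)\C(=C\C(=O)OCC[Si](C)(C)C)O[C@@H](C)C1=O
F3 | step 13 | (6S,7S,8S,10S)-macrolactone, C10 epimer of 26 | COCO[C@H]1[C@H]2C(=C)C(=O)O[C@H]2/C=C(/C)C#CC(=O)O[C@@H](C)C1=O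
F4 | step 10 | methyl (2E,4S,5R,6S)-6-(tert-butyldimethylsilyloxy)-4-(methoxymethoxy)-2-[(4,4,5,5-tetramethyl-1,3,2-dioxaborolan-2-yl)methyl]-5-(triethylsilyloxy)hept-2-enoate | COC(=O)/C(CB1OC(C)(C)C(C)(C)O1)=C/[C@H](OCOC)[C@@H](O[Si](CC)(CC)CC)[C@H](C)O[Si](C)(C)C(C)(C)C
F5 | step 10 | pinacol borate (O6–B) of hydroxy ester 21 | COC(=O)C(=C)[C@@H]([C@@H](OB1OC(C)(C)C(C)(C)O1)/C=C(/C)C#CC(=O)OCC[Si](C)(C)C)[C@H](OCOC)[C@@H](O[Si](CC)(CC)CC)[C@H](C)O[Si](C)(C)C(C)(C)C
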